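## Retrosynthetic overview

1. Feature: the benzene ring of the target, C1(OH)–C2H–C3(OH)–C4H–C5(alkyl)–C6H, holds the same six carbons and two oxygens as a 4-alkyl-6-methyl-2-pyrone. Pyrone C2, C3, C4, C5, C6 and the 6-CH3 carbon become arene C1, C6, C5, C4, C3 and C2, so the chain already sits on the right carbon.
2. Key disconnection: arene C1–C2, from a hydroxyl-bearing carbon to the CH flanked by both OH groups. In the forward direction methoxide cleaves the lactone C2–O1 bond and the former 6-methyl carbon closes onto the ester carbon (Claisen). This is the only ring made in the route, because the pyrone ring is bought as triacetic acid lactone.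
3. Pyrone C4–CH2 bond: Negishi coupling of the 4-tosylate of triacetic acid lactone with the alkylzinc bromide of a C17 bromo ketal.
4. Bromo ketal: hexadecanolide, then Weinreb amide, methyl ketone, dioxolane and Appel bromide.
5. End game: aqueous acid unmasks the methyl ketone.

Key step: step 7

Assumption: hexadecanolide 1 is taken as the 17-membered lactone oxacycloheptadecan-2-one (16 carbons). Its carbonyl carbon becomes C2 and its OCH2 carbon becomes C17 of the heptadecan-2-one chain. The target has no stereocentre.

## Route

Step 1
Reactants: 1 hexadecanolide
Product: 2 16-hydroxy-N-methoxy-N-methylhexadecanamide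
Conditions: MeNH(OMe)·HCl (2 equiv), i-PrMgCl (4 equiv), THF, −20 to 0 °C; aq NH4Cl
Reagents that add atoms: N,O-dimethylhydroxylamine hydrochloride, CNOC.Cl
Why: Weinreb aminolysis of a lactone, in which the chloromagnesium amide made in the flask acylates at the macrolactone carbonyl and the released primary alkoxide cannot re-close a 17-membered ring under these conditions.

Step 2
Reactants: 2 16-hydroxy-N-methoxy-N-methylhexadecanamide
Product: 3 17-hydroxyheptadecan-2-one
Conditions: MeMgBr (3 equiv), THF, 0 °C; aq NH4Cl
Reagents that add atoms: methylmagnesium bromide, C[Mg]Br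
Why: Weinreb ketone synthesis, in which one equivalent of MeMgBr deprotonates the alcohol and the next adds once to the amide, giving a chelated tetrahedral adduct that collapses to the methyl ketone only on work-up, so no tertiary alcohol should form.

Step 3
Reactants: 3 17-hydroxyheptadecan-2-one
Product: 4 15-(2-methyl-1,3-dioxolan-2-yl)pentadecan-1-ol
Conditions: ethylene glycol (5 equiv), p-TsOH·H2O (cat.), toluene, reflux, Dean–Stark
Reagents that add atoms: ethylene glycol, OCCO
Why: Acid-catalysed ketalisation with azeotropic removal of water, in which the five-membered dioxolane from excess glycol is favoured over acyclic mixed ketals with the remote primary alcohol.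

Step 4
Reactants: 4 15-(2-methyl-1,3-dioxolan-2-yl)pentadecan-1-ol
Product: 5 2-(15-bromopentadecyl)-2-methyl-1,3-dioxolane
Conditions: CBr4, PPh3, 2,6-lutidine (0.2 equiv), CH2Cl2, 0 °C
Reagents that add atoms: carbon tetrabromide, BrC(Br)(Br)Br
Why: Appel reaction, in which bromide displaces the alkoxyphosphonium salt of the unhindered primary alcohol in an SN2 step while the lutidine buffer keeps the medium non-acidic for the dioxolane.

Step 5
Reactants: 6 triacetic acid lactone (4-hydroxy-6-methyl-2H-pyran-2-one); 7 p-toluenesulfonyl chloride
Product: 8 6-methyl-2-oxo-2H-pyran-4-yl 4-methylbenzenesulfonate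
Conditions: Et3N (1.3 equiv), CH2Cl2, 0 °C to rt
Reagents that add atoms: p-toluenesulfonyl chloride (7), Cc1ccc(cc1)S(=O)(=O)Cl
Why: O-Sulfonylation of the acidic vinylogous carboxylic acid OH on pyrone C4, which turns that position into a pseudohalide for cross-coupling.

Step 6
Reactants: 5 2-(15-bromopentadecyl)-2-methyl-1,3-dioxolane; 8 6-methyl-2-oxo-2H-pyran-4-yl 4-methylbenzenesulfonate
Product: 10 6-methyl-4-[15-(2-methyl-1,3-dioxolan-2-yl)pentadecyl]-2H-pyran-2-one, via alkylzinc bromide 9 (not isolated)
Conditions: 5, Zn dust (1.5 equiv), I2 (5 mol%), DMA, 80 °C; then 8, PdCl2(dppf) (3 mol%), THF–DMA, 25 to 50 °C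
Reagents that add atoms: zinc, [Zn] (held only in 9; no reagent atom remains in 10)
Why: Direct zinc insertion followed by Negishi coupling, in which the C4 tosylate is a vinylogous acyl sulfonate that adds readily to zerovalent palladium, the bidentate dppf ligand holds back β-hydride elimination of the primary alkyl group, and the mild organozinc reagent is preferred to an alkylmagnesium/Fe(acac)3 system because it neither adds to the lactone carbonyl nor opens the pyrone ring.

Step 7
Reactants: 10 6-methyl-4-[15-(2-methyl-1,3-dioxolan-2-yl)pentadecyl]-2H-pyran-2-one
Product: 12 5-[15-(2-methyl-1,3-dioxolan-2-yl)pentadecyl]benzene-1,3-diol, via Z keto ester 11 (not isolated)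
Conditions: NaOMe (1.5 equiv), dry MeOH–THF, 50 °C, Ar; concentrate; KOt-Bu (3 equiv), toluene–THF, high dilution, reflux with distillation of MeOH, Ar; AcOH (1 equiv per base), 0 °C
Reagents that add atoms: sodium methoxide, C[O-].[Na+] (its OMe group is held only in 11 and leaves again on ring closure)
Why: Proposed new method: attack of methoxide on the acyl carbon C2 cleaves the C2–O1 bond and releases the delocalised sodium dienolate of keto ester 11, whose ester and 2-oxopropyl arms stay on the same side of the former C3=C4 alkene. This dienolate is a resting state, but under KOt-Bu at reflux proton transfer populates the less stable terminal enolate (or the dianion) at the former 6-methyl carbon, which attacks the ester carbon in a favoured 6-(enolendo)-exo-trig Claisen closure, and expulsion of methoxide with enolisation gives the resorcinolate. The closest known reactions are the alkoxide cyclisation of 5-oxohexanoate esters to cyclohexane-1,3-diones, the cyclisation of 3,5-dioxohexanoate esters to phloroglucinol and the nucleophile-induced transformation of 2-pyranones into arenes, whereas the one-flask pyrone-to-resorcinol isomerisation is untested. The selectivity required is C- over O-acylation: O-acylation merely regenerates 10, which methoxide reopens, while C-acylation ends in an aromatic phenolate that cannot revert, and every other intramolecular carbanion–carbonyl pairing in 11 would close a four-membered ring. Attack at C2 rather than C6 is favoured by the hard alkoxide and by the methyl group on C6, E/Z scrambling of the dienolate is harmless because the isomers interconvert and only Z can close, and dilution with strict exclusion of water holds back intermolecular aldol or Michael reactions and saponification. No stereocentre is formed, and the dioxolane is inert to alkoxide and to the brief cold AcOH quench.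

Step 8
Reactants: 12 5-[15-(2-methyl-1,3-dioxolan-2-yl)pentadecyl]benzene-1,3-diol
Product: 13 hansfordiol B, 17-(3,5-dihydroxyphenyl)heptadecan-2-one
Conditions: 1 M aq HCl, THF, rt
Reagents that add atoms: water, O
Why: Acid-catalysed hydrolysis of the dioxolane through its oxocarbenium ion, under dilute acid at room temperature that leaves the resorcinol ring and the saturated chain untouched.

## Compound list

1 | hexadecanolide (oxacycloheptadecan-2-one) | O=C1CCCCCCCCCCCCCCCO1 | starting material
2 | 16-hydroxy-N-methoxy-N-methylhexadecanamide | CON(C)C(=O)CCCCCCCCCCCCCCCO | intermediate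
3 | 17-hydroxyheptadecan-2-one | CC(=O)CCCCCCCCCCCCCCCO | intermediate
4 | 15-(2-methyl-1,3-dioxolan-2-yl)pentadecan-1-ol | CC1(CCCCCCCCCCCCCCCO)OCCO1 | intermediate
5 | 2-(15-bromopentadecyl)-2-methyl-1,3-dioxolane | CC1(CCCCCCCCCCCCCCCBr)OCCO1 | intermediate
6 | triacetic acid lactone (4-hydroxy-6-methyl-2H-pyran-2-one) | CC1=CC(O)=CC(=O)O1 | starting material
7 | p-toluenesulfonyl chloride | Cc1ccc(cc1)S(=O)(=O)Cl | starting material
8 | 6-methyl-2-oxo-2H-pyran-4-yl 4-methylbenzenesulfonate | CC1=CC(OS(=O)(=O)c2ccc(C)cc2)=CC(=O)O1 | intermediate
9 | [15-(2-methyl-1,3-dioxolan-2-yl)pentadecyl]zinc bromide, formed in the flask | CC1(CCCCCCCCCCCCCCC[Zn]Br)OCCO1 | intermediate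
10 | 6-methyl-4-[15-(2-methyl-1,3-dioxolan-2-yl)pentadecyl]-2H-pyran-2-one | CC1=CC(CCCCCCCCCCCCCCCC2(C)OCCO2)=CC(=O)O1 | intermediate
11 | methyl (Z)-3-[15-(2-methyl-1,3-dioxolan-2-yl)pentadecyl]-5-oxohex-2-enoate, present in the flask as its dienolate | COC(=O)/C=C(\CC(C)=O)CCCCCCCCCCCCCCCC1(C)OCCO1 | intermediate
12 | 5-[15-(2-methyl-1,3-dioxolan-2-yl)pentadecyl]benzene-1,3-diol | CC1(CCCCCCCCCCCCCCCc2cc(O)cc(O)c2)OCCO1 | intermediate
13 | hansfordiol B, 17-(3,5-dihydroxyphenyl)heptadecan-2-one | CC(=O)CCCCCCCCCCCCCCCc1cc(O)cc(O)c1 | target

## Step count

Total step count: 8.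
Longest linear sequence: 7 steps (1, 2, 3, 4, 6, 7, 8). Step 5 is a one-step side branch.

## Steps most likely to fail

**Step 7.** Two things may prevent closure. The delocalised dienolate may be very stable, and its ester carbonyl may be strongly deactivated by conjugation with the anion. The terminal enolate would then never be populated enough to cyclise. Intermolecular aldol and Michael condensation, saponification by traces of water, or simple re-lactonisation on quench would consume the material instead.

The fallback uses known chemistry and replaces the ring isomerisation by an aryl–alkyl cross-coupling. It sets out from zinc reagent 9, made from 5 as in step 6. Negishi coupling of 9 with commercial 1,3-bis(benzyloxy)-5-bromobenzene (Brc1cc(OCc2ccccc2)cc(OCc2ccccc2)c1) uses Pd(OAc)2 and SPhos in THF–DMA at 50 °C. It should give 2-{15-[3,5-bis(benzyloxy)phenyl]pentadecyl}-2-methyl-1,3-dioxolane F1. Hydrogenolysis of both benzyl ethers (H2, Pd/C, EtOAc, rt), to which the dioxolane is inert, comes back to the route at 12.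

**Step 6.** Zinc insertion into the unactivated primary bromide may stall. The alkylpalladium intermediate may undergo β-hydride elimination. The tosylate may also be cleaved at sulfur instead of entering C–O oxidative addition.

The fallback changes the nucleophile to a borane made by hydroboration and sets out from 5. E2 elimination (KOt-Bu, THF, 0 °C to rt) should give 2-methyl-2-(pentadec-14-en-1-yl)-1,3-dioxolane F2. Anti-Markovnikov hydroboration with 9-BBN-H (THF, rt) should then give 9-[15-(2-methyl-1,3-dioxolan-2-yl)pentadecyl]-9-borabicyclo[3.3.1]nonane F3. F3 is used directly in a B-alkyl Suzuki–Miyaura coupling with tosylate 8 (PdCl2(dppf), K3PO4, THF–DMF, 50 °C), which comes back to the route at 10.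

**Step 4.** Traces of HBr released during the bromination may cause loss of the dioxolane. A freed ketone would not survive the later organozinc and alkoxide steps.

The fallback changes the order of events and sets out from 3. Appel bromination of the unprotected hydroxy ketone (CBr4, PPh3, CH2Cl2, 0 °C), where no acid-labile group is present, should give 17-bromoheptadecan-2-one F4. Ketalisation (ethylene glycol, p-TsOH, toluene, Dean–Stark), to which a primary alkyl bromide is inert, comes back to the route at 5.

## Further compounds

F1 | step 7 | 2-{15-[3,5-bis(benzyloxy)phenyl]pentadecyl}-2-methyl-1,3-dioxolane | CC1(CCCCCCCCCCCCCCCc2cc(OCc3ccccc3)cc(OCc3ccccc3)c2)OCCO1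
F2 | step 6 | 2-methyl-2-(pentadec-14-en-1-yl)-1,3-dioxolane | CC1(CCCCCCCCCCCCCC=C)OCCO1
F3 | step 6 | 9-[15-(2-methyl-1,3-dioxolan-2-yl)pentadecyl]-9-borabicyclo[3.3.1]nonane | CC1(CCCCCCCCCCCCCCCB2C3CCCC2CCC3)OCCO1
F4 | step 4 | 17-bromoheptadecan-2-one | CC(=O)CCCCCCCCCCCCCCCBr
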